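The lactone ring of the target (O1, C2=O, C3 with the acetoxybutyl chain, C4–Br, C5 with the exocyclic iodomethylene) is traced back to a trisubstituted furan. Its one unsubstituted α-carbon is destined to become C2, and its methyl-bearing α-carbon becomes C5. A [4+2] photooxygenation bridges these two α-carbons with O2. Amine-triggered collapse of the endoperoxide then turns C2–H into C2=O and leaves OH on C5, the furan oxygen and its four carbons persisting as the lactone. The substrate is (R)-1-(4-bromo-5-methylfuran-3-yl)butyl acetate, made from 3,4-dibromofuran by exchange/acylation, CBS reduction and bromine-directed α-lithiation/methylation.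

Key step: step 6

Remark: N-methoxy-N-methylbutanamide is assumed to be purchased; the carbinol carbon is R in every compound from 5 onward (O > ring carbon > propyl > H throughout), and C5 of 12 and 14 is an uncontrolled centre that is erased later.

Step 1
Reactants: 1 3,4-dibromofuran; 2 N-methoxy-N-methylbutanamide
Product: 4 1-(4-bromofuran-3-yl)butan-1-one, via 4-bromo-3-lithiofuran 3 (not isolated)
Conditions: n-BuLi (1.05 equiv), Et2O, −78 °C; then 2, −78 → −40 °C; 1 M aq HCl, 0 °C
Reagents that add atoms: none
Why: Bromine–lithium exchange on the symmetric dibromide can give only one monolithio species, which holds its position at −78 °C and is acylated by the Weinreb amide (Weinreb ketone synthesis) without over-addition, because the chelated tetrahedral adduct collapses only on acidic work-up.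

Step 2
Reactants: 4 1-(4-bromofuran-3-yl)butan-1-one
Product: 5 (R)-1-(4-bromofuran-3-yl)butan-1-ol
Conditions: (S)-Me-CBS (10 mol %), BH3·SMe2 (0.7 equiv), THF, −20 °C; MeOH quench
Reagents that add atoms: none
Why: Corey–Bakshi–Shibata reduction: with the bromofuryl ring as the large and n-propyl as the small ketone substituent, the (S)-oxazaborolidine–borane complex should deliver hydride to the Si face and so set the (R)-carbinol centre, the same sense as for aryl n-alkyl ketones.

Step 3
Reactants: 5 (R)-1-(4-bromofuran-3-yl)butan-1-ol
Product: 6 (R)-[1-(4-bromofuran-3-yl)butoxy](tert-butyl)dimethylsilane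
Conditions: TBSCl (1.2 equiv), imidazole (2.5 equiv), DMF, rt
Reagents that add atoms: tert-butyldimethylsilyl chloride, CC(C)(C)[Si](C)(C)Cl
Why: Imidazole-promoted O-silylation of a secondary alcohol leaves the stereocentre untouched and masks the hydroxyl as a bulky, poorly coordinating, base-stable ether for the lithiation.

Step 4
Reactants: 6 (R)-[1-(4-bromofuran-3-yl)butoxy](tert-butyl)dimethylsilane
Product: 8 (R)-[1-(4-bromo-5-methylfuran-3-yl)butoxy](tert-butyl)dimethylsilane, via 5-lithiofuran 7 (not isolated)
Conditions: LDA (1.2 equiv), THF, −78 °C; MeI (3 equiv), −78 → 0 °C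
Reagents that add atoms: iodomethane, CI
Why: Directed α-lithiation: LDA, which does not exchange aryl bromides, removes the α-proton flanked by the ring oxygen and the inductively acidifying C–Br (the known site for 3-bromofurans), the bulky silyloxyalkyl group discouraging attack at the other α-carbon, and the furyllithium is then C-methylated by SN2 on iodomethane.

Step 5
Reactants: 8 (R)-[1-(4-bromo-5-methylfuran-3-yl)butoxy](tert-butyl)dimethylsilane
Product: 10 (R)-1-(4-bromo-5-methylfuran-3-yl)butyl acetate, via furyl carbinol 9 (not isolated)
Conditions: TBAF (1.2 equiv), THF, 0 °C → rt; then Et3N, DMAP (cat.), Ac2O (4 equiv), 0 °C → rt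
Reagents that add atoms: acetic anhydride, CC(=O)OC(C)=O
Why: Fluoride-induced Si–O cleavage is followed in the same flask by DMAP-catalysed O-acetylation; both events occur at oxygen, so the configuration is retained, and the acid-sensitive furyl carbinol never meets acid.

Step 6
Reactants: 10 (R)-1-(4-bromo-5-methylfuran-3-yl)butyl acetate
Product: 12 (R)-1-(4-bromo-5-hydroxy-5-methyl-2-oxo-2,5-dihydrofuran-3-yl)butyl acetate (C5 epimer mixture), via furan endoperoxide 11 (not isolated)
Conditions: O2, hν (visible), tetraphenylporphyrin (cat.), i-Pr2NEt (3 equiv), CH2Cl2, −78 °C; then warm to rt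
Reagents that add atoms: dioxygen, O=O
Why: Sensitised singlet oxygen should add suprafacially as the 2π partner across the two furan α-carbons (the 4π diene) to give the 2,3,7-trioxabicyclo[2.2.1]heptene 11; the amine then removes the only bridgehead hydrogen while the O–O bond breaks, so that carbon becomes the lactone C=O and the methyl-bearing carbon keeps an oxygen as the hemiketal OH (Kornblum–DeLaMare fragmentation). The closest known reaction type is the base-mediated photooxygenation of α-unsubstituted furans to γ-hydroxybutenolides. No new ring remains in the product: the transient peroxide bridge closes by concerted [4+2] cycloaddition and is opened again, and the lactone ring is the furan ring itself. The one new stereocentre, the hemiketal C5, is not controlled (either face of the flat furan can be attacked and the lactol can epimerise by ring–chain tautomerism), which is harmless because C5 becomes sp2 in step 7; the (R)-carbinol centre is not involved. The selectivity needed is the direction of the fragmentation, and it is secured because the second bridgehead carries methyl instead of hydrogen, while chemoselectivity follows from the furan being the only electron-rich diene present. The hindered amine should not attack the acetate or the vinylogous acyl bromide at low temperature.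

Step 7
Reactants: 12 (R)-1-(4-bromo-5-hydroxy-5-methyl-2-oxo-2,5-dihydrofuran-3-yl)butyl acetate
Product: 13 (R)-1-(4-bromo-5-methylidene-2-oxo-2,5-dihydrofuran-3-yl)butyl acetate
Conditions: P2O5 (2 equiv), CH2Cl2, rt, dark; used promptly
Reagents that add atoms: none
Why: Acid-promoted dehydration of a γ-hydroxy-γ-methylbutenolide (a cyclic pseudo-acid): ionisation at the hemiketal carbon gives an oxygen-stabilised cation that can lose a proton only from the methyl group, since C4 carries bromine, giving the exocyclic enol lactone while the acetate, attached next to the electron-poor C3, should resist ionisation.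

Step 8
Reactants: 13 (R)-1-(4-bromo-5-methylidene-2-oxo-2,5-dihydrofuran-3-yl)butyl acetate
Product: 15 (R)-1-[(5Z)-4-bromo-5-(iodomethylidene)-2-oxo-2,5-dihydrofuran-3-yl]butyl acetate, via chloro iodomethyl lactone 14 (not isolated)
Conditions: ICl (1.05 equiv), CH2Cl2, −78 °C, dark; then i-Pr2NEt (1.5 equiv), −78 → 0 °C
Reagents that add atoms: iodine monochloride, ClI
Why: Halogenation–dehydrohalogenation of an alkylidene butenolide: I+ adds to the terminal carbon of the enol-lactone alkene and chloride to the oxocarbenium carbon C5, and loss of HCl, possible only towards the CH2I group, should give the Z-alkene because iodine avoids the C4 bromine (allylic strain) and lies syn to the ring oxygen; the (R)-centre is untouched and the product is the target.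

Compound list
1 | 3,4-dibromofuran | Brc1cocc1Br | starting material
2 | N-methoxy-N-methylbutanamide | CCCC(=O)N(C)OC | starting material
3 | 4-bromo-3-lithiofuran | [Li]c1cocc1Br | intermediate (not isolated)
4 | 1-(4-bromofuran-3-yl)butan-1-one | CCCC(=O)c1cocc1Br | intermediate
5 | (R)-1-(4-bromofuran-3-yl)butan-1-ol | CCC[C@@H](O)c1cocc1Br | intermediate
6 | (R)-[1-(4-bromofuran-3-yl)butoxy](tert-butyl)dimethylsilane | CCC[C@@H](O[Si](C)(C)C(C)(C)C)c1cocc1Br | intermediate
7 | (R)-[1-(4-bromo-5-lithiofuran-3-yl)butoxy](tert-butyl)dimethylsilane | CCC[C@@H](O[Si](C)(C)C(C)(C)C)c1coc([Li])c1Br | intermediate (not isolated)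
8 | (R)-[1-(4-bromo-5-methylfuran-3-yl)butoxy](tert-butyl)dimethylsilane | CCC[C@@H](O[Si](C)(C)C(C)(C)C)c1coc(C)c1Br | intermediate
9 | (R)-1-(4-bromo-5-methylfuran-3-yl)butan-1-ol | CCC[C@@H](O)c1coc(C)c1Br | intermediate (not isolated)
10 | (R)-1-(4-bromo-5-methylfuran-3-yl)butyl acetate | CCC[C@@H](OC(C)=O)c1coc(C)c1Br | intermediate
11 | (R)-1-(5-bromo-4-methyl-2,3,7-trioxabicyclo[2.2.1]hept-5-en-6-yl)butyl acetate, bridgeheads as a mixture | CCC[C@@H](OC(C)=O)C1=C(Br)C2(C)OOC1O2 | intermediate (not isolated)
12 | (R)-1-(4-bromo-5-hydroxy-5-methyl-2-oxo-2,5-dihydrofuran-3-yl)butyl acetate, C5 epimer mixture | CCC[C@@H](OC(C)=O)C1=C(Br)C(C)(O)OC1=O | intermediate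
13 | (R)-1-(4-bromo-5-methylidene-2-oxo-2,5-dihydrofuran-3-yl)butyl acetate | CCC[C@@H](OC(C)=O)C1=C(Br)C(=C)OC1=O | intermediate
14 | (R)-1-[4-bromo-5-chloro-5-(iodomethyl)-2-oxo-2,5-dihydrofuran-3-yl]butyl acetate, C5 epimer mixture | CCC[C@@H](OC(C)=O)C1=C(Br)C(Cl)(CI)OC1=O | intermediate (not isolated)
15 | (R)-1-[(5Z)-4-bromo-5-(iodomethylidene)-2-oxo-2,5-dihydrofuran-3-yl]butyl acetate | CCC[C@@H](OC(C)=O)C1=C(Br)/C(=C/I)OC1=O | target

Total step count: 8. Longest linear sequence: 8 steps (1 → 15, fully linear).

Steps most likely to fail, in order of risk:

Step 6. The cycloaddition may be slow on a furan deactivated by bromine, the amine may quench singlet oxygen, or the endoperoxide may decay by paths other than deprotonative fragmentation. The fallback is a non-photochemical oxidative ring opening that sets out from 10 and forms the same C2=O and C5–O bonds. NBS with NaHCO3 in aqueous acetone at −20 °C should open the furan to the cis keto enal (R)-1-[(2E)-3-bromo-1,4-dioxopent-2-en-2-yl]butyl acetate F1. Pinnick oxidation (NaClO2, NaH2PO4, 2-methyl-2-butene, t-BuOH/H2O) should then give (2E)-2-[(1R)-1-acetoxybutyl]-3-bromo-4-oxopent-2-enoic acid F2. F2 is the open-chain tautomer of the lactol and should close spontaneously, so the route is rejoined at 12.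

Step 8. The dehydrochlorination may give poor control of the alkene geometry, and chloride or the amine may substitute at the vinylogous acyl bromide carbon C4. The fallback sets out from 13 and uses neither chloride nor amine. Hydroxy-iodination with NIS in aqueous acetone at 0 °C should give the isolable iodo lactol (R)-1-[4-bromo-5-hydroxy-5-(iodomethyl)-2-oxo-2,5-dihydrofuran-3-yl]butyl acetate F3. Dehydration of F3 with P2O5 in CH2Cl2, as in step 7, proceeds through the cation and should favour the thermodynamically preferred Z-alkene. The route is rejoined at 15.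

Step 4. Deprotonation may compete at the α-carbon next to the silyloxyalkyl group, or the bromine may migrate in the lithiated furan before methylation. The fallback sets out from ketone 4 and replaces metalation by electrophilic substitution and cross-coupling. NBS in DMF should brominate the α-carbon next to C–Br, because the acyl group deactivates the other α-position, giving 1-(4,5-dibromofuran-3-yl)butan-1-one F4. Negishi coupling with MeZnCl and Pd(PPh3)4 in THF should react selectively at the α-bromide to give 1-(4-bromo-5-methylfuran-3-yl)butan-1-one F5. CBS reduction of F5 with (S)-Me-CBS and BH3·SMe2 then rejoins the route at 9, which is acetylated (Ac2O, Et3N, DMAP) to 10 with no silyl group needed.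

Further compounds
F1 | step 6 | (R)-1-[(2E)-3-bromo-1,4-dioxopent-2-en-2-yl]butyl acetate | CCC[C@@H](OC(C)=O)/C(C=O)=C(\Br)C(C)=O
F2 | step 6 | (2E)-2-[(1R)-1-acetoxybutyl]-3-bromo-4-oxopent-2-enoic acid | CCC[C@@H](OC(C)=O)/C(C(=O)O)=C(\Br)C(C)=O
F3 | step 8 | (R)-1-[4-bromo-5-hydroxy-5-(iodomethyl)-2-oxo-2,5-dihydrofuran-3-yl]butyl acetate, C5 epimer mixture | CCC[C@@H](OC(C)=O)C1=C(Br)C(O)(CI)OC1=O
F4 | step 4 | 1-(4,5-dibromofuran-3-yl)butan-1-one | CCCC(=O)c1coc(Br)c1Br
F5 | step 4 | 1-(4-bromo-5-methylfuran-3-yl)butan-1-one | CCCC(=O)c1coc(C)c1Br
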